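## Structural features

The target is the tetradecanoate ester of a C13 norisoprenoid: one carbocycle, a cyclohexane (ring A, ionone numbering C1–C6), whose C5–C6 bond is spanned by an epoxide oxygen, so the core is a 7-oxabicyclo[4.1.0]heptane. C1 carries two methyl groups, C5 one methyl group, C6 the (E)-3-oxobut-1-enyl chain (C7=C8, C9 ketone) and C3 the acyloxy group. C1, C6 and C5 are three contiguous fully substituted carbons; C5 and C6 are neighbouring stereocentres held cis by the oxirane, and the third stereocentre, C3, lies 1,3 to C5 with its oxygen on the ring face opposite the epoxide oxygen (3S,5R,6S). The fragile groups are the tetrasubstituted epoxide (opened by acid, and open to transannular attack at C6 by a free C3 hydroxyl on the opposite face), the enone (conjugate addition, reduction) and the ester (hydrolysis). The carbon skeleton is that of commercial cyclocitral and ionone terpenoids, so the real difficulty is stereochemical: an enantiopure epoxide on a tetrasubstituted alkene, and an oxygen on C3, a ring methylene with no neighbouring functional group, in a defined relation to that epoxide. The key step uses this feature: once C5–C6 is an epoxide the ring has no allylic C–H bond, C2 is neopentyl next to C1 and C4 is deactivated by the C5–O bond, which leaves the C3 methylene between C2 and C4 as the site an oxidising enzyme should prefer.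

## Logic of the disconnections

9 to 7 and 8: the acyl–oxygen bond of the C3 ester is cut. The fatty chain carries no stereochemistry, and removing it keeps all earlier intermediates small and keeps an ester away from a whole-cell biotransformation. This takes fourteen carbons off the problem. The forward step must acylate at oxygen without breaking the C3–O bond and without letting acid reach the epoxide.

7 to 6: the C3–O bond is cut, back to a C–H bond. This removes the remote stereocentre and leaves the cis epoxide as the only stereochemical task. The forward step must pick C3 among three ring methylenes and five methyl groups, must deliver oxygen to the face anti to the epoxide oxygen, and must run under neutral conditions that spare epoxide and enone. This is asked of an enzyme active site.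

6 to 4 and 5: the C7=C8 double bond is cut. The four-carbon enone arm comes off as 5, and the (E) geometry follows from the stabilised ylide. What remains is a ten-carbon ring aldehyde. The forward step must olefinate a formyl group on a fully substituted epoxide carbon; since 4 has no α-hydrogen, C5 and C6 cannot epimerise.

4 to 3: no skeletal bond is cut; C7 is moved from the aldehyde to the alcohol oxidation level. The hydroxyl of 3 is the handle that the enantioselective epoxidation needs. The forward oxidation must be non-acidic.

3 to 2: the C5–O and C6–O bonds are cut. Both quaternary stereocentres arise in a single oxygen transfer directed by the allylic hydroxyl, and the cut removes all stereochemistry, since 2 is achiral. The forward step must control the face of a tetrasubstituted alkene through the chiral catalyst, which fixes the choice of tartrate enantiomer.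

2 to 1: the C7–H bond made by hydride is removed, back to the commercial aldehyde 1. The forward step needs 1,2-selective reduction only.

## Other disconnections considered

Alternative 1: The cut removes the C5–C6 ring bond together with the C6–O bond of the epoxide, leading back to methyl (5S)-5-(tert-butyldimethylsilyloxy)-2-chloro-3,3-dimethyl-7-oxooctanoate A1. Forward, KOtBu would form the α-chloro ester enolate, which adds to the methyl ketone and closes the six-membered ring. The tertiary alkoxide then displaces chloride (intramolecular Darzens condensation) to give methyl (1S,4S,6R)-4-(tert-butyldimethylsilyloxy)-2,2,6-trimethyl-7-oxabicyclo[4.1.0]heptane-1-carboxylate A2.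
- In its favour: ring and epoxide form in one operation, the cis fusion is automatic, and the C3 oxygen is present from the start, so no C–H oxidation is needed.
- Against it: A1 is a β-silyloxy ketone, and the same base can enolise toward C4 and expel silanolate. The proton to be removed sits on a neopentyl carbon next to C1, while the ketone offers more accessible acidic protons whose enolates can attack the ester.
- The configuration of C5 and C6 relative to C3 rests on 1,3-induction in the ring closure, which is not assured. A1 itself needs a multistep enantioselective synthesis.
- Comparison on structure: both plans create C5 and C6 together with a forced cis relationship, and here the alternative is the equal of the chosen plan. It is the better one in that C3 is secured by conventional means.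
- Comparison on mechanism: the chosen plan sets the absolute configuration of the epoxide by a chiral catalyst; the alternative sets it by relay from C3.
- Comparison on step economy: the alternative is clearly longer. After A2 the ester must be taken to the aldehyde, olefinated with 5, desilylated and acylated with 8, in addition to the steps that make A1.

Alternative 2: The cut is made at the C6–C7 bond and at the C5–O bond of the epoxide. This gives (2S,4S)-4-(tert-butyldimethylsilyloxy)-2-chloro-2,6,6-trimethylcyclohexan-1-one A3 and tert-butyl{[(2S,3E)-4-iodobut-3-en-2-yl]oxy}dimethylsilane A4. Forward, A4 would be converted by tBuLi and then CeCl3 into the alkenyl–CeCl2 reagent, which adds to the carbonyl of A3. The alkoxide then displaces the neighbouring tertiary chloride with inversion and closes the epoxide, giving the bis(tert-butyldimethylsilyl) ether A5 of (3S,5R,6S,9S)-5,6-epoxy-3-hydroxy-5,6-dihydro-β-ionol.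
- In its favour: ring and side chain are joined convergently with the (E) geometry fixed, C3 comes from a building block, and the epoxide configuration follows mechanistically from the chloride-bearing stereocentre.
- Against it: the carbonyl of A3 lies between two fully substituted carbons. The nucleophile must add on the face syn to chlorine so that oxygen and chlorine become anti, whereas the polar Felkin–Anh preference of α-chloro ketones is for approach anti to the halogen. A chlorohydrin of the wrong relative configuration cannot close.
- A3 requires a tertiary chloride to be set cis to the C3 silyl ether. C9 arrives at the alcohol level and needs desilylation, allylic oxidation with MnO2 and then acylation with 8. tBuLi is pyrophoric.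
- Comparison on structure: the alternative is convergent and on this point the better plan.
- Comparison on mechanism: it uses polar addition and SN2 closure, both known, instead of an unprecedented enzymatic hydrogen abstraction, which is again a point for the alternative. It moves the stereochemical burden onto the synthesis of A3 and onto an uncertain facial preference.
- Comparison on step economy: the longest linear sequence is about equal to that of the chosen plan (two steps to each fragment, the union, three steps after it), but the total count is higher.

Key step: step 5

Remark: the tartrate for step 2 is fixed as D-(−)-diethyl tartrate, because the alkene of 2 has the substitution pattern of geraniol (methyl cis to the hydroxymethyl group), for which this enantiomer makes the methyl-bearing epoxide carbon R, as C5 requires.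

Remark: a stoichiometric amine base is used beside catalytic DMAP in the last step, so that no free HCl meets the epoxide.

Assumption: a CYP101-family enzyme or active-site variant that accepts 6 is taken to be obtainable by screening; the route is otherwise independent of this choice.

## Route

Step 1
Reactants: 1 β-cyclocitral (2,6,6-trimethylcyclohex-1-ene-1-carbaldehyde)
Product: 2 β-cyclogeraniol ((2,6,6-trimethylcyclohex-1-en-1-yl)methanol)
Conditions: NaBH4, MeOH, 0 °C
Reagents that add atoms: none
Why: Hydride reduction of the aldehyde carbonyl (1,2-addition); the hindered, tetrasubstituted β-carbon of the enal does not compete as an acceptor, and no stereocentre is formed.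

Step 2
Reactants: 2 β-cyclogeraniol
Product: 3 [(1R,6R)-2,2,6-trimethyl-7-oxabicyclo[4.1.0]heptan-1-yl]methanol
Conditions: Ti(OiPr)4 (10 mol %), D-(−)-diethyl tartrate (12 mol %), tBuOOH, 4 Å MS, CH2Cl2, −20 °C
Reagents that add atoms: tert-butyl hydroperoxide, CC(C)(C)OO
Why: Sharpless asymmetric epoxidation: the alkoxide of 2 and tBuOOH bind to the chiral complex formed from Ti(OiPr)4 and the tartrate, which transfers the peroxide oxygen to one face of the C5=C6 bond and so sets both quaternary stereocentres at once, necessarily cis. With D-(−)-diethyl tartrate the oxygen should enter on the face that makes C5 R, by the same facial rule that holds for geraniol.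

Step 3
Reactants: 3 [(1R,6R)-2,2,6-trimethyl-7-oxabicyclo[4.1.0]heptan-1-yl]methanol
Product: 4 (1S,6R)-2,2,6-trimethyl-7-oxabicyclo[4.1.0]heptane-1-carbaldehyde
Conditions: nPr4N[RuO4] (5 mol %), N-methylmorpholine N-oxide, 4 Å MS, CH2Cl2, rt
Reagents that add atoms: none
Why: Ley–Griffith oxidation: the perruthenate salt, reoxidised by the N-oxide, takes the primary alcohol to the aldehyde under neutral, anhydrous conditions that leave the acid-sensitive tetrasubstituted epoxide intact. The α-carbon is fully substituted, so epimerisation is impossible (the descriptor at that carbon changes from R to S only because the formyl group outranks C5).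

Step 4
Reactants: 4 (1S,6R)-2,2,6-trimethyl-7-oxabicyclo[4.1.0]heptane-1-carbaldehyde; 5 1-(triphenylphosphoranylidene)propan-2-one
Product: 6 (5R,6S)-5,6-epoxy-5,6-dihydro-β-ionone ((E)-4-[(1S,6R)-2,2,6-trimethyl-7-oxabicyclo[4.1.0]heptan-1-yl]but-3-en-2-one)
Conditions: toluene, 100 °C
Reagents that add atoms: 1-(triphenylphosphoranylidene)propan-2-one (5), CC(=O)C=P(c1ccccc1)(c1ccccc1)c1ccccc1
Why: Wittig olefination with a ketone-stabilised ylide: reversible oxaphosphetane formation leads to the (E)-enone, and the neutral conditions spare the epoxide. Compound 4 has no α-hydrogen, so C5 and C6 are not touched.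

Step 5
Reactants: 6 (5R,6S)-5,6-epoxy-5,6-dihydro-β-ionone
Product: 7 (3S,5R,6S)-5,6-epoxy-3-hydroxy-5,6-dihydro-β-ionone ((E)-4-[(1S,4S,6R)-4-hydroxy-2,2,6-trimethyl-7-oxabicyclo[4.1.0]heptan-1-yl]but-3-en-2-one)
Conditions: E. coli whole cells co-expressing a CYP101B1-type cytochrome P450 variant, its ferredoxin, ferredoxin reductase and a glucose dehydrogenase; air (O2), D-glucose, NADH (recycled), KH2PO4/K2HPO4 buffer pH 7.4, 2% DMSO, 30 °C
Reagents that add atoms: dioxygen, O=O
Why: Proposed new method: the enzyme activates O2 at its heme iron with two electrons relayed from NADH through ferredoxin reductase and ferredoxin, and the resulting oxoiron porphyrin radical cation abstracts the C3 hydrogen that lies on the ring face opposite the epoxide oxygen; the C3 radical then captures the iron-bound hydroxyl (oxygen rebound) faster than it can invert, so the new C3–O bond replaces that hydrogen with retention. The closest known reaction type is the cytochrome P450 hydroxylation of β-ionone and related norisoprenoids at C3 and the 3-hydroxylation of carotenoid β-rings; what is new is the epoxide as substrate class. No ring is closed. The one new stereocentre, C3 (S), is controlled by the active site, which must hold 6 so that only the hydrogen anti to the epoxide oxygen reaches the oxo unit, since the substrate itself offers little facial bias. The step needs selectivity for C3 over C2, C4 and the methyl groups and for the anti face: in 6 no allylic C–H remains, C2 is neopentyl and screened by the C1 methyl groups, C4 is deactivated by the adjacent C5–O bond, and the enone carbonyl is expected to serve as the polar anchor that points ring A toward the iron. A variant with this selectivity would have to be identified by screening wild-type CYP101 enzymes and active-site mutants, and further oxidation of 7 to the C3 ketone would be limited by stopping at partial conversion.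

Step 6
Reactants: 7 (3S,5R,6S)-5,6-epoxy-3-hydroxy-5,6-dihydro-β-ionone; 8 myristoyl chloride (tetradecanoyl chloride)
Product: 9 (3S,5R,6S)-5,6-epoxy-3-(tetradecanoyloxy)-5,6-dihydro-β-ionone ((1R,3S,6S)-1,5,5-trimethyl-6-[(E)-3-oxobut-1-en-1-yl]-7-oxabicyclo[4.1.0]heptan-3-yl tetradecanoate), the target
Conditions: Et3N, DMAP (cat.), CH2Cl2, 0 °C to rt
Reagents that add atoms: myristoyl chloride (8), CCCCCCCCCCCCCC(=O)Cl
Why: DMAP-catalysed acylation (nucleophilic acyl substitution at the acid chloride) of the secondary C3 alcohol; the C3–O bond is not broken, so the configuration is retained. Et3N traps HCl before it can open the epoxide or trigger transannular attack.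

## Compound list

1 | β-cyclocitral (2,6,6-trimethylcyclohex-1-ene-1-carbaldehyde) | CC1=C(C=O)C(C)(C)CCC1 | starting material
2 | β-cyclogeraniol ((2,6,6-trimethylcyclohex-1-en-1-yl)methanol) | CC1=C(CO)C(C)(C)CCC1 | intermediate
3 | [(1R,6R)-2,2,6-trimethyl-7-oxabicyclo[4.1.0]heptan-1-yl]methanol | C1CC(C)(C)[C@]2(CO)O[C@]2(C)C1 | intermediate
4 | (1S,6R)-2,2,6-trimethyl-7-oxabicyclo[4.1.0]heptane-1-carbaldehyde | C1CC(C)(C)[C@]2(C=O)O[C@]2(C)C1 | intermediate
5 | 1-(triphenylphosphoranylidene)propan-2-one | CC(=O)C=P(c1ccccc1)(c1ccccc1)c1ccccc1 | starting material
6 | (5R,6S)-5,6-epoxy-5,6-dihydro-β-ionone | C1CC(C)(C)[C@]2(/C=C/C(C)=O)O[C@]2(C)C1 | intermediate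
7 | (3S,5R,6S)-5,6-epoxy-3-hydroxy-5,6-dihydro-β-ionone | O[C@H]1CC(C)(C)[C@]2(/C=C/C(C)=O)O[C@]2(C)C1 | intermediate
8 | myristoyl chloride (tetradecanoyl chloride) | CCCCCCCCCCCCCC(=O)Cl | starting material
9 | (1R,3S,6S)-1,5,5-trimethyl-6-[(E)-3-oxobut-1-en-1-yl]-7-oxabicyclo[4.1.0]heptan-3-yl tetradecanoate | CCCCCCCCCCCCCC(=O)O[C@H]1CC(C)(C)[C@]2(/C=C/C(C)=O)O[C@]2(C)C1 | target

## Step count and least certain steps

Total: 6 steps. Longest linear sequence: 6 steps (1 to 9); 5 and 8 are purchased.

Step 5 (key step, proposed new method). What is most likely to go wrong: hydroxylation at another position (C2, C4 or a methyl group) or on the face syn to the epoxide, because no screened enzyme binds 6 in the required orientation. Also possible are further oxidation of the new alcohol to the ketone, and reduction of the enone or hydrolytic opening of the epoxide by host enzymes during long incubations. The reason is that these enzymes are known for substrates with a flat cyclohexene ring, and the epoxide changes both shape and polarity of ring A.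

Step 2. What is most likely to go wrong: slow turnover and erosion of enantioselectivity, with Lewis-acid opening of the product on long reaction times. The alkene is tetrasubstituted and flanked by the quaternary C1, so binding and oxygen transfer within the chiral complex are slow. The fallback replaces catalyst control by resolution and sets out from 2. VO(acac)2 and tBuOOH give the racemic epoxy alcohol rac-[(1R,6R)-2,2,6-trimethyl-7-oxabicyclo[4.1.0]heptan-1-yl]methanol F1. Esterification with (S)-2-methoxy-2-phenylacetic acid (DCC, DMAP) gives [(1R,6R)-2,2,6-trimethyl-7-oxabicyclo[4.1.0]heptan-1-yl]methyl (2S)-2-methoxy-2-phenylacetate F2 and its (1S,6S) diastereomer F3, which would be separated by chromatography or crystallisation. Saponification of F2 (LiOH, THF/H2O) comes back to the route at 3.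

Step 4. What is most likely to go wrong: sluggish olefination of the neopentyl-type aldehyde by the weakly nucleophilic ylide, with thermal decomposition of the epoxy aldehyde competing on prolonged heating. The fallback replaces the olefination by an aldol addition and elimination and sets out from 4. The lithium enolate of acetone (LiN(iPr)2, acetone, THF, −78 °C) is smaller than the ylide and should add to the aldehyde to give 4-hydroxy-4-[(1R,6R)-2,2,6-trimethyl-7-oxabicyclo[4.1.0]heptan-1-yl]butan-2-one F4 as a mixture of carbinol epimers. MsCl and Et3N convert it into 3-oxo-1-[(1R,6R)-2,2,6-trimethyl-7-oxabicyclo[4.1.0]heptan-1-yl]butyl methanesulfonate F5, which on addition of DBU undergoes E1cB elimination to the (E)-enone and comes back to the route at 6.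

## Further compounds

F1 | step 2 | rac-[(1R,6R)-2,2,6-trimethyl-7-oxabicyclo[4.1.0]heptan-1-yl]methanol (racemate, cis-fused; written without stereodescriptors) | OCC12OC1(C)CCCC2(C)C
F2 | step 2 | [(1R,6R)-2,2,6-trimethyl-7-oxabicyclo[4.1.0]heptan-1-yl]methyl (2S)-2-methoxy-2-phenylacetate | C1CC(C)(C)[C@]2(COC(=O)[C@@H](OC)c3ccccc3)O[C@]2(C)C1
F3 | step 2 | [(1S,6S)-2,2,6-trimethyl-7-oxabicyclo[4.1.0]heptan-1-yl]methyl (2S)-2-methoxy-2-phenylacetate | C1CC(C)(C)[C@@]2(COC(=O)[C@@H](OC)c3ccccc3)O[C@@]2(C)C1
F4 | step 4 | 4-hydroxy-4-[(1R,6R)-2,2,6-trimethyl-7-oxabicyclo[4.1.0]heptan-1-yl]butan-2-one (both carbinol epimers) | C1CC(C)(C)[C@]2(C(O)CC(C)=O)O[C@]2(C)C1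
F5 | step 4 | 3-oxo-1-[(1R,6R)-2,2,6-trimethyl-7-oxabicyclo[4.1.0]heptan-1-yl]butyl methanesulfonate (both epimers at the sulfonate carbon) | C1CC(C)(C)[C@]2(C(OS(C)(=O)=O)CC(C)=O)O[C@]2(C)C1
A1 | alternative 1 | methyl (5S)-5-(tert-butyldimethylsilyloxy)-2-chloro-3,3-dimethyl-7-oxooctanoate | CC(C)(C)[Si](C)(C)O[C@H](CC(C)=O)CC(C)(C)C(Cl)C(=O)OC
A2 | alternative 1 | methyl (1S,4S,6R)-4-(tert-butyldimethylsilyloxy)-2,2,6-trimethyl-7-oxabicyclo[4.1.0]heptane-1-carboxylate | CC(C)(C)[Si](C)(C)O[C@H]1CC(C)(C)[C@]2(C(=O)OC)O[C@]2(C)C1
A3 | alternative 2 | (2S,4S)-4-(tert-butyldimethylsilyloxy)-2-chloro-2,6,6-trimethylcyclohexan-1-one | CC(C)(C)[Si](C)(C)O[C@H]1CC(C)(C)C(=O)[C@@](C)(Cl)C1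
A4 | alternative 2 | tert-butyl{[(2S,3E)-4-iodobut-3-en-2-yl]oxy}dimethylsilane | I/C=C/[C@H](C)O[Si](C)(C)C(C)(C)C
A5 | alternative 2 | bis(tert-butyldimethylsilyl) ether of (3S,5R,6S,9S)-5,6-epoxy-3-hydroxy-5,6-dihydro-β-ionol | CC(C)(C)[Si](C)(C)O[C@H]1CC(C)(C)[C@]2(/C=C/[C@H](C)O[Si](C)(C)C(C)(C)C)O[C@]2(C)C1
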